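The dimer is cut into two copies of one monomer, a cis-lactone guaianolide: one copy is dehydrogenated to a dienone, and Diels–Alder union (C2–C4′, C14–C15′) with the other, then aerobic C2 hydroxylation, finishes the target. Everything rests on building the monomer's hydroazulene in one operation by a rhodium-catalysed allene–vinylcyclopropane [5+2] cycloaddition of an acyclic allenyl dienyl siloxycyclopropane: the ring-fusion bond C1–C5 and the bond C9–C10 form while the cyclopropane opens. The step exploits the exocyclic methylene C10=C14 beside ring-fusion carbon C1 (an allene's spectator double bond) and the seven-membered ring C1, C5–C10, and it leaves a C6=C7 enol silane for the lactone (guaianolide numbering).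

Key step: step 7

Numbering: guaianolide numbers are used throughout, also for acyclic precursors (cyclopentane C1–C5; cycloheptane C1, C5–C10; C14 on C10; C15 on C4; lactone O–C6 and C7–C11(=C13)–C12=O). Primed numbers denote the dienophile-derived half. α is the face of the ring-fusion hydrogens H1 and H5.

Remark: the SMILES is read as having H6 and H7 cis in both halves (cis-fused lactones: 6α-O, 7α-C11, 7β-H), and the route is built to deliver this; 2-bromoacrolein is taken as a purchasable reagent, distilled before use.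

Step 1
Reactants: 1 2-bromoacrolein; 2 allenylboronic acid pinacol ester
Product: 4 (R)-2-bromohex-1-en-5-yn-3-ol, via pinacol borate ester 3 (not isolated)
Conditions: (R)-TRIP (3,3′-bis(2,4,6-triisopropylphenyl)-BINOL hydrogen phosphate, 5 mol %), 4 Å MS, toluene, −20 °C; aq. NaHCO3 work-up
Reagents that add atoms: none
Why: Chiral-phosphoric-acid-catalysed asymmetric propargylboration, in which the allenylboronate adds through a closed six-membered SE2′ transition state held by the chiral phosphate, so that the acid enantiomer selects the aldehyde face and should set C3 as (R) (the mirror-image acid is used if the sense proves opposite).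

Step 2
Reactants: 4 (R)-2-bromohex-1-en-5-yn-3-ol
Product: 5 (R)-tert-butyl[(2-bromohex-1-en-5-yn-3-yl)oxy]dimethylsilane
Conditions: TBSCl, imidazole, DMF, 0 °C to rt
Reagents that add atoms: TBSCl, CC(C)(C)[Si](C)(C)Cl
Why: Standard silyl ether formation on a secondary alcohol, which leaves C3 untouched and gives the group that later relays chirality.

Step 3
Reactants: 6 (1-ethoxycyclopropoxy)trimethylsilane
Product: 8 1-ethynylcyclopropan-1-ol, via 1-ethoxycyclopropan-1-ol 7 (not isolated)
Conditions: MeOH, rt, evaporate; then HC≡CMgBr (3 equiv), THF, 0 to 60 °C; aq. NH4Cl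
Reagents that add atoms: ethynylmagnesium bromide, C#C[Mg]Br
Why: Methanolysis frees the cyclopropanone hemiketal, whose magnesium alkoxide collapses to cyclopropanone that is trapped by Grignard 1,2-addition of the acetylide, with no stereocentre formed.

Step 4
Reactants: 8 1-ethynylcyclopropan-1-ol
Product: 9 triethyl[(1-ethynylcyclopropyl)oxy]silane
Conditions: TESOTf, 2,6-lutidine, CH2Cl2, −78 °C
Reagents that add atoms: TESOTf, CC[Si](CC)(CC)OS(=O)(=O)C(F)(F)F
Why: Silyl triflate silylation of the tertiary cyclopropanol gives the 1-siloxycyclopropane that later becomes a labile C7 enol silane.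

Step 5
Reactants: 9 triethyl[(1-ethynylcyclopropyl)oxy]silane; 5 (R)-tert-butyl[(2-bromohex-1-en-5-yn-3-yl)oxy]dimethylsilane
Product: 11 (4R,6E)-4-(tert-butyldimethylsilyloxy)-5-methylene-7-[1-(triethylsilyloxy)cyclopropyl]hept-6-en-1-yne, via (E)-alkenyl pinacol boronate 10 (not isolated)
Conditions: HBpin (1.1 equiv), Cp2Zr(H)Cl (5 mol %), Et3N (10 mol %), neat, 60 °C; then 5, Pd(dppf)Cl2 (5 mol %), aq. K3PO4, THF, 50 °C
Reagents that add atoms: none
Why: Zirconium-catalysed syn-hydroboration gives the (E)-alkenylboronate, and Suzuki–Miyaura coupling with the 1,1-disubstituted vinyl bromide forms C4–C5 with retention of alkene geometry under copper-free conditions that should spare the terminal alkyne.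

Step 6
Reactants: 11 (4R,6E)-4-(tert-butyldimethylsilyloxy)-5-methylene-7-[1-(triethylsilyloxy)cyclopropyl]hept-6-en-1-yne
Product: 13 (5R,7E)-5-(tert-butyldimethylsilyloxy)-6-methylene-8-[1-(triethylsilyloxy)cyclopropyl]octa-1,2,7-triene, via propargylic amine 12 (not isolated)
Conditions: (CH2O)n (2.5 equiv), copper iodide CuI (0.5 equiv), Cy2NH (1.8 equiv), 1,4-dioxane, reflux
Reagents that add atoms: paraformaldehyde (as formaldehyde), C=O
Why: Crabbé homologation, in which the copper acetylide undergoes a Mannich reaction and a copper-mediated 1,5-hydride shift with loss of imine turns the propargylic amine into the terminal allene C1=C10=C14 without touching C3.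

Step 7
Reactants: 13 (5R,7E)-5-(tert-butyldimethylsilyloxy)-6-methylene-8-[1-(triethylsilyloxy)cyclopropyl]octa-1,2,7-triene
Product: 14 cis-fused hydroazulene (1αH,5αH)-3α-(tert-butyldimethylsilyloxy)-7-(triethylsilyloxy)-11,12,13-trinorguaia-4(15),6,10(14)-triene
Conditions: [Rh(CO)2Cl]2 (5 mol %), toluene (0.02 M), 80 °C, argon
Reagents that add atoms: none
Why: Monovalent rhodium coordinates the vinylcyclopropane and cleaves the C7–C9 bond to a σ-alkyl/π-allyl rhodacyclohexene; the proximal allene π-bond C1=C10 then inserts at the allyl terminus C5 (C1–C5 formed) and C(sp3)–C(sp2) reductive elimination forms C9–C10, leaving the C6=C7 enol silane and the exocyclic C10=C14 alkene. The closest known reaction type is the rhodium-catalysed intramolecular [5+2] cycloaddition of allenes with vinylcyclopropanes, for which 1-oxygenated cyclopropanes are the most reactive five-carbon partners. The cyclopentane closes by 5-exo carbometalation of the tethered allene (three-atom tether C2–C3–C4), and the cycloheptene closes by reductive elimination from the eight-membered rhodacycle, in effect a two-carbon insertion into the opened cyclopropane. C1 and C5 are created cis because allyl and allene carbons are joined suprafacially on one metal centre, and their absolute sense is relayed from C3, whose OTBS group is expected to sit pseudo-equatorially on the convex face of the forming methylenecyclopentane, that is cis to H1 and H5. The step needs reaction at the internal rather than the terminal allene π-bond, which is inherent to the tether length, and it needs the conjugated C4=C15 methylene to stay a spectator, which is secured because C4 lies in the tether so that no intramolecular [4+2] geometry with the allene exists; any minor C1/C5 diastereomer is separable at 14 or 16 before C3 is oxidised.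

Step 8
Reactants: 14 cis-fused hydroazulene enol silane
Product: 16 (1αH,5αH,6βH)-6α-hydroxy-3α-(tert-butyldimethylsilyloxy)-11,12,13-trinorguaia-4(15),10(14)-dien-7-one, via 6-silyloxy ketone 15 (not isolated)
Conditions: mCPBA (1.05 equiv), NaHCO3, CH2Cl2, −40 °C; then citric acid, MeOH–H2O, 0 °C
Reagents that add atoms: mCPBA, O=C(OO)c1cccc(Cl)c1
Why: Rubottom oxidation, in which the enol silane (by far the most electron-rich alkene) is epoxidised on the convex α-face because the β-face is covered by the cis-fused methylenecyclopentane, and silyl migration then hydrolysis give the 6α-hydroxy ketone with H6 trans to H5.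

Step 9
Reactants: 16 6α-hydroxy 7-ketone
Product: 18 (1αH,5αH,6βH)-3α-(tert-butyldimethylsilyloxy)-13-norguaia-4(15),7(11),10(14)-trien-12,6α-olide, via ester phosphorane 17 (not isolated)
Conditions: Ph3P=C=C=O (1.5 equiv), toluene, 100 °C
Reagents that add atoms: (triphenylphosphoranylidene)ketene, O=C=C=P(c1ccccc1)(c1ccccc1)c1ccccc1
Why: The alcohol adds to the ketene ylide and the resulting ester phosphorane closes the butenolide by intramolecular Wittig olefination of the C7 ketone under neutral conditions, so C6 is not epimerised.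

Step 10
Reactants: 18 butenolide
Product: 19 (1αH,5αH,6βH,7βH)-3α-(tert-butyldimethylsilyloxy)-13-norguaia-4(15),10(14)-dien-12,6α-olide (cis-fused lactone)
Conditions: Cu(OAc)2 (5 mol %), 1,2-bis(diphenylphosphino)benzene (5 mol %), (EtO)2MeSiH (2 equiv), t-BuOH (2 equiv), toluene, rt
Reagents that add atoms: none
Why: Copper hydride conjugate reduction, in which hydride should reach C7 on the face of H6 because the other face of the flat butenolide is covered by C5 and the carbobicycle, giving the cis-fused lactone (7β-H) while isolated alkenes do not react.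

Step 11
Reactants: 19 cis-fused lactone
Product: 22 (1αH,5αH,6βH,7βH)-3α-(tert-butyldimethylsilyloxy)guaia-4(15),10(14),11(13)-trien-12,6α-olide, via Mannich base 20 (not isolated), via ammonium iodide 21 (not isolated)
Conditions: LDA, THF, −78 °C; CH2=NMe2+ I−, −78 to 0 °C; then MeI, MeOH, rt; then aq. NaHCO3, CH2Cl2, rt
Reagents that add atoms: dimethylmethyleneiminium iodide, C=[N+](C)C.[I-]
Why: Mannich reaction of the lactone enolate followed by quaternisation and Hofmann-type elimination installs the C11=C13 methylene, and C7, not being α to the carbonyl, keeps its configuration.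

Step 12
Reactants: 22 silyl-protected α-methylene lactone
Product: 23 (1αH,5αH,6βH,7βH)-3α-hydroxyguaia-4(15),10(14),11(13)-trien-12,6α-olide
Conditions: HF·pyridine, pyridine, THF, 0 °C to rt
Reagents that add atoms: none
Why: Fluoride cleavage of the silyl ether under buffered, non-basic conditions that the α-methylene lactone tolerates.

Step 13
Reactants: 23 allylic alcohol
Product: 24 (1αH,5αH,6βH,7βH)-3-oxoguaia-4(15),10(14),11(13)-trien-12,6α-olide (7-epi-dehydrozaluzanin C)
Conditions: DMP, NaHCO3, CH2Cl2, 0 °C to rt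
Reagents that add atoms: none
Why: Dess–Martin oxidation of the allylic alcohol gives the cross-conjugated enone under neutral conditions and erases the C3 control centre.

Step 14
Reactants: 24 7-epi-dehydrozaluzanin C (one part of the batch)
Product: 25 (1αH,5αH,6βH,7βH)-3-(triethylsilyloxy)guaia-2,4(15),10(14),11(13)-tetraen-12,6α-olide
Conditions: TESOTf (1.2 equiv), Et3N (2 equiv), CH2Cl2, −78 to −20 °C
Reagents that add atoms: TESOTf, CC[Si](CC)(CC)OS(=O)(=O)C(F)(F)F
Why: Soft enolisation (silyl triflate and amine) can only occur toward C2 and gives the silyl dienol ether needed for Saegusa oxidation.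

Step 15
Reactants: 25 silyl dienol ether; 24 7-epi-dehydrozaluzanin C (3 equiv, excess recovered)
Product: 29 target dimer (2α-hydroxy; C2–C4′ bond β on the diene-derived half and cis to H5′ on the dienophile-derived half), via dienone 26 (not isolated), via deoxy adduct 27 (not isolated), via hydroperoxide 28 (not isolated)
Conditions: Pd(OAc)2 (1.1 equiv), MeCN, O2 (1 atm), rt, dark; then PPh3, 0 °C
Reagents that add atoms: dioxygen, O=O
Why: Saegusa oxidation turns 25 into dienone 26, whose s-cis-locked diene C2=C1–C10=C14 adds in a Diels–Alder reaction to the exocyclic enone C4′=C15′ of 24 on its convex face (cis to H5′), the C14–C15′ bond leading so that the spiro centre C4′ is fixed, after which the tertiary, α-keto and allylic C2–H of 27 is autoxidised through a planar C2 radical or dienol that should take up oxygen on the α-face (cis to H5; the β-face is flanked by H6 and by the C3′ carbonyl of the spiro ring, and the C2 configuration of 27 is therefore immaterial), and PPh3 reduces hydroperoxide 28 to the alcohol.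

Compound list
1 | 2-bromoacrolein | C=C(Br)C=O | starting material
2 | allenylboronic acid pinacol ester | C=C=CB1OC(C)(C)C(C)(C)O1 | starting material
3 | pinacol borate ester of (R)-2-bromohex-1-en-5-yn-3-ol (not isolated) | C=C(Br)[C@H](OB1OC(C)(C)C(C)(C)O1)CC#C | intermediate
4 | (R)-2-bromohex-1-en-5-yn-3-ol | C=C(Br)[C@H](O)CC#C | intermediate
5 | (R)-tert-butyl[(2-bromohex-1-en-5-yn-3-yl)oxy]dimethylsilane | C=C(Br)[C@H](O[Si](C)(C)C(C)(C)C)CC#C | intermediate
6 | (1-ethoxycyclopropoxy)trimethylsilane | CCOC1(O[Si](C)(C)C)CC1 | starting material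
7 | 1-ethoxycyclopropan-1-ol (not isolated) | CCOC1(O)CC1 | intermediate
8 | 1-ethynylcyclopropan-1-ol | C#CC1(O)CC1 | intermediate
9 | triethyl[(1-ethynylcyclopropyl)oxy]silane | C#CC1(O[Si](CC)(CC)CC)CC1 | intermediate
10 | (E)-2-{2-[1-(triethylsilyloxy)cyclopropyl]vinyl}-4,4,5,5-tetramethyl-1,3,2-dioxaborolane (not isolated) | CC[Si](CC)(CC)OC1(/C=C/B2OC(C)(C)C(C)(C)O2)CC1 | intermediate
11 | (4R,6E)-4-(tert-butyldimethylsilyloxy)-5-methylene-7-[1-(triethylsilyloxy)cyclopropyl]hept-6-en-1-yne | C#CC[C@@H](O[Si](C)(C)C(C)(C)C)C(=C)/C=C/C1(O[Si](CC)(CC)CC)CC1 | intermediate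
12 | N,N-dicyclohexyl propargylic amine of 11 (Mannich base, not isolated) | C(N(C1CCCCC1)C1CCCCC1)C#CC[C@@H](O[Si](C)(C)C(C)(C)C)C(=C)/C=C/C1(O[Si](CC)(CC)CC)CC1 | intermediate
13 | (5R,7E)-5-(tert-butyldimethylsilyloxy)-6-methylene-8-[1-(triethylsilyloxy)cyclopropyl]octa-1,2,7-triene | C=C=CC[C@@H](O[Si](C)(C)C(C)(C)C)C(=C)/C=C/C1(O[Si](CC)(CC)CC)CC1 | intermediate
14 | (1αH,5αH)-3α-(tert-butyldimethylsilyloxy)-7-(triethylsilyloxy)-11,12,13-trinorguaia-4(15),6,10(14)-triene (cis-fused; OTBS cis to H1 and H5) | C=C1[C@H](O[Si](C)(C)C(C)(C)C)C[C@H]2C(=C)CCC(O[Si](CC)(CC)CC)=C[C@H]21 | intermediate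
15 | 6α-(triethylsilyloxy) 7-ketone (not isolated) | C=C1[C@H](O[Si](C)(C)C(C)(C)C)C[C@H]2C(=C)CCC(=O)[C@H](O[Si](CC)(CC)CC)[C@H]21 | intermediate
16 | (1αH,5αH,6βH)-6α-hydroxy-3α-(tert-butyldimethylsilyloxy)-11,12,13-trinorguaia-4(15),10(14)-dien-7-one | C=C1[C@H](O[Si](C)(C)C(C)(C)C)C[C@H]2C(=C)CCC(=O)[C@H](O)[C@H]21 | intermediate
17 | 6α-O-(triphenylphosphoranylidene)acetate of 16 (not isolated) | C=C1[C@H](O[Si](C)(C)C(C)(C)C)C[C@H]2C(=C)CCC(=O)[C@H](OC(=O)C=P(c3ccccc3)(c3ccccc3)c3ccccc3)[C@H]21 | intermediate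
18 | (1αH,5αH,6βH)-3α-(tert-butyldimethylsilyloxy)-13-norguaia-4(15),7(11),10(14)-trien-12,6α-olide (butenolide) | C=C1[C@H](O[Si](C)(C)C(C)(C)C)C[C@H]2C(=C)CCC3=CC(=O)O[C@@H]3[C@H]21 | intermediate
19 | (1αH,5αH,6βH,7βH)-3α-(tert-butyldimethylsilyloxy)-13-norguaia-4(15),10(14)-dien-12,6α-olide (cis-fused lactone) | C=C1[C@H](O[Si](C)(C)C(C)(C)C)C[C@H]2C(=C)CC[C@@H]3CC(=O)O[C@@H]3[C@H]21 | intermediate
20 | 11-(dimethylaminomethyl) lactone (Mannich base, C11 epimers, not isolated) | C=C1[C@H](O[Si](C)(C)C(C)(C)C)C[C@H]2C(=C)CC[C@@H]3C(CN(C)C)C(=O)O[C@@H]3[C@H]21 | intermediate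
21 | 11-(trimethylammoniomethyl) lactone iodide (not isolated) | C=C1[C@H](O[Si](C)(C)C(C)(C)C)C[C@H]2C(=C)CC[C@@H]3C(C[N+](C)(C)C)C(=O)O[C@@H]3[C@H]21.[I-] | intermediate
22 | (1αH,5αH,6βH,7βH)-3α-(tert-butyldimethylsilyloxy)guaia-4(15),10(14),11(13)-trien-12,6α-olide | C=C1[C@H](O[Si](C)(C)C(C)(C)C)C[C@H]2C(=C)CC[C@@H]3C(=C)C(=O)O[C@@H]3[C@H]21 | intermediate
23 | (1αH,5αH,6βH,7βH)-3α-hydroxyguaia-4(15),10(14),11(13)-trien-12,6α-olide | C=C1[C@H](O)C[C@H]2C(=C)CC[C@@H]3C(=C)C(=O)O[C@@H]3[C@H]21 | intermediate
24 | (1αH,5αH,6βH,7βH)-3-oxoguaia-4(15),10(14),11(13)-trien-12,6α-olide (7-epi-dehydrozaluzanin C) | C=C1C(=O)C[C@H]2C(=C)CC[C@@H]3C(=C)C(=O)O[C@@H]3[C@H]21 | intermediate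
25 | (1αH,5αH,6βH,7βH)-3-(triethylsilyloxy)guaia-2,4(15),10(14),11(13)-tetraen-12,6α-olide | C=C1C(O[Si](CC)(CC)CC)=C[C@H]2C(=C)CC[C@@H]3C(=C)C(=O)O[C@@H]3[C@H]21 | intermediate
26 | (5αH,6βH,7βH)-3-oxoguaia-1,4(15),10(14),11(13)-tetraen-12,6α-olide (dienone, not isolated) | C=C1C(=O)C=C2C(=C)CC[C@@H]3C(=C)C(=O)O[C@@H]3[C@H]21 | intermediate
27 | 2-deoxy Diels–Alder adduct (C2–H; C2 configuration immaterial, all other centres as in 29; not isolated) | C=C1C(=O)C2C3=C(CC[C@@H]4C(=C)C(=O)O[C@@H]4[C@@H]13)CC[C@]21C(=O)C[C@H]2C(=C)CC[C@@H]3C(=C)C(=O)O[C@@H]3[C@H]21 | intermediate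
28 | 2α-hydroperoxide of the adduct (not isolated) | C=C1C(=O)[C@]2(OO)C3=C(CC[C@@H]4C(=C)C(=O)O[C@@H]4[C@@H]13)CC[C@]21C(=O)C[C@H]2C(=C)CC[C@@H]3C(=C)C(=O)O[C@@H]3[C@H]21 | intermediate
29 | CNP0269880.1: spiro Diels–Alder dimer, 2α-hydroxy, C2–C4′ bond β at C2 and cis to H5′ at C4′, both lactones cis-fused | C=C1C(=O)[C@]2(O)C3=C(CC[C@@H]4C(=C)C(=O)O[C@@H]4[C@@H]13)CC[C@]21C(=O)C[C@H]2C(=C)CC[C@@H]3C(=C)C(=O)O[C@@H]3[C@H]21 | target

Total step count: 15. Longest linear sequence: 13 steps (steps 3 to 15 from 6, or steps 1, 2 and 5 to 15 from 1).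

Steps most likely to fail

Step 7. The rhodium catalyst may be held by the conjugated diene, or may oligomerise or isomerise the terminal allene faster than it inserts, and the relay of facial selectivity from C3 to C1/C5 may be weak. The fallback sets out from 11 and comes back at 16. Alkyne 11 is deprotonated (n-BuLi, THF, −78 °C) and alkylated with (trimethylsilyl)methyl triflate to give the propargylsilane F1. The more robust alkyne–vinylcyclopropane [5+2] cycloaddition ([Rh(CO)2Cl]2, or CpRu(MeCN)3PF6) still forms C1–C5 and C9–C10 and gives the cycloheptadiene allylsilane F2. Rubottom oxidation (mCPBA, then citric acid) proceeds through the 6-silyloxy ketone F3 to the hydroxy ketone F4. Protodesilylation (CF3CO2H, CH2Cl2, 0 °C) then protonates C1 on the α-face, cis to H5, and moves the double bond to C10=C14, which gives 16.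

Step 15. The dienone may dimerise with itself, oxygen capture at C2 may occur with poor facial selectivity, or autoxidation may spread to other allylic positions. The fallback sets out from 25 and 24 and comes back at 29. The Saegusa oxidation and Diels–Alder reaction are run with the same reagents under argon so that the deoxy adduct 27 is isolated. Soft enolisation (TESOTf, Et3N, CH2Cl2, −78 °C) of its more acidic C2–H gives the silyl dienol ether F5. Two-electron oxygen transfer from dimethyldioxirane (acetone, −78 °C) to the C2=C3 bond gives the 2-silyloxy ketone F6, which citric acid hydrolyses to 29.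

Step 6. The hot copper-mediated conditions may open the siloxycyclopropane or polymerise the diene, or the propargylic amine may fail to fragment. The fallback sets out from 11 and comes back at 13. Hydroxymethylation of the lithium acetylide (n-BuLi, paraformaldehyde, THF) gives the propargylic alcohol F7. Mitsunobu reaction with 2-nitrobenzenesulfonylhydrazine (PPh3, DEAD, THF, −15 °C to rt) gives the sulfonylhydrazide F8. This loses sulfinic acid to the propargylic diazene F9, and retro-ene loss of dinitrogen from F9 gives allene 13 at room temperature.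

Further compounds
F1 | step 7 | (4R,6E)-4-(tert-butyldimethylsilyloxy)-5-methylene-7-[1-(triethylsilyloxy)cyclopropyl]-1-(trimethylsilylmethyl)hept-6-en-1-yne (propargylsilane) | C[Si](C)(C)CC#CC[C@@H](O[Si](C)(C)C(C)(C)C)C(=C)/C=C/C1(O[Si](CC)(CC)CC)CC1
F2 | step 7 | (5αH)-3α-(tert-butyldimethylsilyloxy)-7-(triethylsilyloxy)-14-(trimethylsilyl)-11,12,13-trinorguaia-1(10),4(15),6-triene | C=C1[C@H](O[Si](C)(C)C(C)(C)C)CC2=C(C[Si](C)(C)C)CCC(O[Si](CC)(CC)CC)=C[C@H]21
F3 | step 7 | 6α-(triethylsilyloxy) 7-ketone of the allylsilane series | C=C1[C@H](O[Si](C)(C)C(C)(C)C)CC2=C(C[Si](C)(C)C)CCC(=O)[C@H](O[Si](CC)(CC)CC)[C@H]21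
F4 | step 7 | (5αH,6βH)-6α-hydroxy-3α-(tert-butyldimethylsilyloxy)-14-(trimethylsilyl)-11,12,13-trinorguaia-1(10),4(15)-dien-7-one | C=C1[C@H](O[Si](C)(C)C(C)(C)C)CC2=C(C[Si](C)(C)C)CCC(=O)[C@H](O)[C@H]21
F5 | step 15 | C3 triethylsilyl dienol ether of adduct 27 | C=C1C(O[Si](CC)(CC)CC)=C2C3=C(CC[C@@H]4C(=C)C(=O)O[C@@H]4[C@@H]13)CC[C@]21C(=O)C[C@H]2C(=C)CC[C@@H]3C(=C)C(=O)O[C@@H]3[C@H]21
F6 | step 15 | 2α-(triethylsilyloxy) derivative of 29 | C=C1C(=O)[C@]2(O[Si](CC)(CC)CC)C3=C(CC[C@@H]4C(=C)C(=O)O[C@@H]4[C@@H]13)CC[C@]21C(=O)C[C@H]2C(=C)CC[C@@H]3C(=C)C(=O)O[C@@H]3[C@H]21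
F7 | step 6 | (5R,7E)-5-(tert-butyldimethylsilyloxy)-6-methylene-8-[1-(triethylsilyloxy)cyclopropyl]oct-7-en-2-yn-1-ol | OCC#CC[C@@H](O[Si](C)(C)C(C)(C)C)C(=C)/C=C/C1(O[Si](CC)(CC)CC)CC1
F8 | step 6 | N-propargyl-N-(2-nitrobenzenesulfonyl)hydrazine derived from F7 | NN(CC#CC[C@@H](O[Si](C)(C)C(C)(C)C)C(=C)/C=C/C1(O[Si](CC)(CC)CC)CC1)S(=O)(=O)c1ccccc1[N+](=O)[O-]
F9 | step 6 | propargylic diazene derived from F8 | N=NCC#CC[C@@H](O[Si](C)(C)C(C)(C)C)C(=C)/C=C/C1(O[Si](CC)(CC)CC)CC1
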